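## Retrosynthetic overview

- The target is released last by cleaving only the O–Si bond of a C2 silyl ketal, so the C2–O bond and the C2 configuration are not touched.
- Key disconnection C2–C1′: an enantioselective, dearomative palladium-catalysed allylic alkylation of an aromatic 2,3-bis(silyloxy)-4-methylbenzofuran with the complete, unprotected side-chain allylic acetate. This joins the two halves and sets C2.
- The aromatic benzofuran comes from 2-hydroxy-4-methylbenzofuran-3(2H)-one, made from 2′-methylacetophenone by ortho C–H hydroxylation and Riley oxidation.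
- The side chain comes from geranyl acetate by allylic oxidation, iridium-catalysed redox allylation (sets C8′) and cross-metathesis to the prenyl terminus.
- Ring order: the benzene ring is bought; the furanone ring closes in step 2 (hemiacetal), is aromatised to the furan in step 3 and dearomatised in step 7.

Assumption: the C2 hemiketal can in principle epimerise by ring–chain tautomerism to the open 1,2-diketone, so it is treated as a stereocentre that holds under cold, buffered conditions and is unveiled only in the last step.

## Route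

Step 1
Reactants: 1 2′-methylacetophenone
Product: 3 1-(2-hydroxy-6-methylphenyl)ethanone, via aryl trifluoroacetate 2 (not isolated)
Conditions: Pd(OCOCF3)2 (5 mol %), PhI(OCOCF3)2 (2 equiv), ClCH2CH2Cl, 80 °C; then MeOH/H2O, rt
Reagents that add atoms: [bis(trifluoroacetoxy)iodo]benzene FC(F)(F)C(=O)OI(OC(=O)C(F)(F)F)c1ccccc1
Why: Ketone-directed ortho C–H oxygenation through a divalent/tetravalent palladium cycle, in which the acetyl oxygen steers palladation to the only free ortho position (the other carries the methyl group), C–O reductive elimination gives the aryl trifluoroacetate and mild solvolysis frees the phenol; no stereocentre is formed.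

Step 2
Reactants: 3 1-(2-hydroxy-6-methylphenyl)ethanone
Product: 5 2-hydroxy-4-methyl-1-benzofuran-3(2H)-one (racemic), via arylglyoxal 4 (not isolated)
Conditions: SeO2 (1.3 equiv), 1,4-dioxane/H2O (20:1), 100 °C
Reagents that add atoms: selenium dioxide O=[Se]=O
Why: Riley oxidation of the aryl methyl ketone to the arylglyoxal, whose very electrophilic aldehyde is trapped at once by the ortho phenol as the five-membered cyclic hemiacetal; the C2 centre is racemic and is erased in step 3.

Step 3
Reactants: 5 2-hydroxy-4-methyl-1-benzofuran-3(2H)-one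
Product: 7 4-methyl-2-(triisopropylsilyloxy)-3-(trimethylsilyloxy)-1-benzofuran, via 2-silyloxy ketone 6 (not isolated)
Conditions: iPr3SiOSO2CF3 (1.05 equiv), 2,6-lutidine, CH2Cl2, −78 °C; then Me3SiOSO2CF3 (1.2 equiv), Et3N, 0 °C; pentane trituration, filtration, no aqueous work-up
Reagents that add atoms: triisopropylsilyl trifluoromethanesulfonate CC(C)[Si](OS(=O)(=O)C(F)(F)F)(C(C)C)C(C)C; trimethylsilyl trifluoromethanesulfonate C[Si](C)(C)OS(=O)(=O)C(F)(F)F
Why: O-silylation of the hemiacetal hydroxyl followed by soft enolisation/O-silylation of the acidic C2–H ketone (silyl enol ether formation), which aromatises the five-membered ring to a benzofuran carrying a robust silyl group on O2 and a labile one on O3; no stereocentre remains.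

Step 4
Reactants: 8 geranyl acetate
Product: 9 (2E,6E)-8-hydroxy-3,7-dimethylocta-2,6-dien-1-yl acetate
Conditions: SeO2 (0.1 equiv), t-BuOOH (3 equiv), salicylic acid (0.1 equiv), CH2Cl2, rt
Reagents that add atoms: tert-butyl hydroperoxide CC(C)(C)OO (terminal oxygen source, relayed by catalytic selenium dioxide O=[Se]=O)
Why: Sharpless–Umbreit allylic oxidation (ene reaction then [2,3]-sigmatropic shift), which is selective for the E-methyl group of the electron-richer terminal alkene, the C2=C3 alkene being deactivated by the allylic acetate; no stereocentre is formed.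

Step 5
Reactants: 9 (2E,6E)-8-hydroxy-3,7-dimethylocta-2,6-dien-1-yl acetate
Product: 10 (2E,6E,8R)-8-hydroxy-3,7-dimethylundeca-2,6,10-trien-1-yl acetate
Conditions: [Ir(cod)Cl]2 (2.5 mol %), (R)-BINAP (5 mol %), Cs2CO3 (20 mol %), 3-nitrobenzoic acid (10 mol %), allyl acetate (10 equiv), THF, 100 °C, sealed tube
Reagents that add atoms: allyl acetate C=CCOC(C)=O
Why: Krische redox-triggered carbonyl allylation, in which the cyclometallated π-allyl iridium C,O-benzoate dehydrogenates the primary allylic alcohol to the enal and transfers its allyl group through a closed chair transition state, (R)-BINAP directing attack to the Re face to give the 8R carbinol (sense by analogy with aryl and alkenyl carbinols, to be confirmed by Mosher analysis), while the trisubstituted allylic acetate ionises far more slowly than the excess allyl acetate.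

Step 6
Reactants: 10 (2E,6E,8R)-8-hydroxy-3,7-dimethylundeca-2,6,10-trien-1-yl acetate
Product: 11 (2E,6E,8R)-8-hydroxy-3,7,11-trimethyldodeca-2,6,10-trien-1-yl acetate
Conditions: second-generation Grubbs catalyst RuCl2(=CHPh)(PCy3)(H2IMes) (5 mol %), 2-methyl-2-butene/CH2Cl2, rt
Reagents that add atoms: 2-methyl-2-butene CC=C(C)C
Why: Olefin cross-metathesis that converts only the monosubstituted terminal alkene into the prenyl group, the two trisubstituted alkenes being inert at room temperature; the C8 stereocentre is not involved.

Step 7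
Reactants: 7 4-methyl-2-(triisopropylsilyloxy)-3-(trimethylsilyloxy)-1-benzofuran; 11 (2E,6E,8R)-8-hydroxy-3,7,11-trimethyldodeca-2,6,10-trien-1-yl acetate
Product: 12 (2S)-2-[(2E,6E,8R)-8-hydroxy-3,7,11-trimethyldodeca-2,6,10-trien-1-yl]-4-methyl-2-(triisopropylsilyloxy)-1-benzofuran-3(2H)-one
Conditions: Pd2(dba)3·CHCl3 (2.5 mol %), DACH-phenyl Trost ligand (7.5 mol %, the antipode that furnishes 2S), Bu4N[Ph3SiF2] (10 mol %), degassed CH2Cl2, 0 °C to rt
Reagents that add atoms: none
Why: Proposed new method: zerovalent palladium with the Trost ligand ionises the allylic acetate to a syn π-allyl cation, the acetate counter-ion (started by a trace of fluoride) strips the labile O3–SiMe3 group of 7, and the resulting aromatic benzofuran-3-olate attacks the unsubstituted allyl terminus through C2 on one enantiotopic face inside the chiral pocket, so the furan ring is dearomatised, the C2–C1′ bond forms with the E alkene retained and C2 is set by catalyst control (the bulky O2 silyl group suppresses silyl migration and C3 attack, and any O-allyl product re-ionises and funnels to C2); the closest known chemistry is the Tsuji–Trost asymmetric allylic alkylation of silyl enol ethers and 1,2-enediol derivatives and the ligand-controlled linear geranylation of oxindole enolates.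

The (2S) descriptor of 12 is the same spatial arrangement as (2R) in the target; it changes only because O–Si outranks the ring oxygen. The choice of ligand antipode must be settled on the first run.

Step 8
Reactants: 12 (2S)-2-[(2E,6E,8R)-8-hydroxy-3,7,11-trimethyldodeca-2,6,10-trien-1-yl]-4-methyl-2-(triisopropylsilyloxy)-1-benzofuran-3(2H)-one
Product: 13 (2R)-2-hydroxy-2-[(2E,6E,8R)-8-hydroxy-3,7,11-trimethyldodeca-2,6,10-trien-1-yl]-4-methyl-1-benzofuran-3(2H)-one
Conditions: HF·pyridine, pyridine, THF, 0 °C; pH 7 phosphate buffer quench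
Reagents that add atoms: none
Why: Fluoride-mediated desilylation under buffered, weakly acidic conditions cleaves only the O–Si bond, so the C2–O bond and its configuration are retained and the hemiketal is protonated at once instead of existing as a ring-opening alkoxide; the alkenes and the allylic alcohol are inert.

## Compound list

1 | 2′-methylacetophenone | CC(=O)c1ccccc1C | starting material
2 | 2-acetyl-3-methylphenyl trifluoroacetate | CC(=O)c1c(C)cccc1OC(=O)C(F)(F)F | intermediate
3 | 1-(2-hydroxy-6-methylphenyl)ethanone | CC(=O)c1c(C)cccc1O | intermediate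
4 | 2-(2-hydroxy-6-methylphenyl)-2-oxoacetaldehyde | O=CC(=O)c1c(C)cccc1O | intermediate
5 | 2-hydroxy-4-methyl-1-benzofuran-3(2H)-one (racemic) | Cc1cccc2OC(O)C(=O)c12 | intermediate
6 | 4-methyl-2-(triisopropylsilyloxy)-1-benzofuran-3(2H)-one (racemic) | Cc1cccc2OC(O[Si](C(C)C)(C(C)C)C(C)C)C(=O)c12 | intermediate
7 | 4-methyl-2-(triisopropylsilyloxy)-3-(trimethylsilyloxy)-1-benzofuran | Cc1cccc2oc(O[Si](C(C)C)(C(C)C)C(C)C)c(O[Si](C)(C)C)c12 | intermediate
8 | geranyl acetate, (2E)-3,7-dimethylocta-2,6-dien-1-yl acetate | CC(C)=CCC/C(C)=C/COC(C)=O | starting material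
9 | (2E,6E)-8-hydroxy-3,7-dimethylocta-2,6-dien-1-yl acetate | OC/C(C)=C/CC/C(C)=C/COC(C)=O | intermediate
10 | (2E,6E,8R)-8-hydroxy-3,7-dimethylundeca-2,6,10-trien-1-yl acetate | C=CC[C@@H](O)/C(C)=C/CC/C(C)=C/COC(C)=O | intermediate
11 | (2E,6E,8R)-8-hydroxy-3,7,11-trimethyldodeca-2,6,10-trien-1-yl acetate | CC(C)=CC[C@@H](O)/C(C)=C/CC/C(C)=C/COC(C)=O | intermediate
12 | (2S)-2-[(2E,6E,8R)-8-hydroxy-3,7,11-trimethyldodeca-2,6,10-trien-1-yl]-4-methyl-2-(triisopropylsilyloxy)-1-benzofuran-3(2H)-one | CC(C)=CC[C@@H](O)/C(C)=C/CC/C(C)=C/C[C@@]1(O[Si](C(C)C)(C(C)C)C(C)C)Oc2cccc(C)c2C1=O | intermediate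
13 | (2R)-2-hydroxy-2-[(2E,6E,8R)-8-hydroxy-3,7,11-trimethyldodeca-2,6,10-trien-1-yl]-4-methyl-1-benzofuran-3(2H)-one | CC(C)=CC[C@@H](O)/C(C)=C/CC/C(C)=C/C[C@@]1(O)Oc2cccc(C)c2C1=O | target

## Step count and risks

Total steps: 8. Longest linear sequence: 5 steps (1, 2, 3, 7, 8 from compound 1; equally 4, 5, 6, 7, 8 from compound 8).

**Step 7 (most likely to fail).** The risks are C3 instead of C2 attack through the ketene-acetal reactivity of 7 or silyl migration, branched instead of linear allylation, and an unknown level and sense of enantioselection. The fallback makes the stereocentre by C–O instead of C–C bond formation. It sets out from 3 and 11. Bromination of 3 (CuBr2, EtOAc/CHCl3, reflux) gives 2-bromo-1-(2-hydroxy-6-methylphenyl)ethanone F1. NaOAc in EtOH closes it to 4-methyl-1-benzofuran-3(2H)-one F2. F2 (2 equiv, to limit double allylation) is C-allylated with 11 under Pd(PPh3)4/Cs2CO3 in THF to 2-[(2E,6E,8R)-8-hydroxy-3,7,11-trimethyldodeca-2,6,10-trien-1-yl]-4-methyl-1-benzofuran-3(2H)-one F3 as both C2 epimers. Its potassium enolate (KN(SiMe3)2, 2.2 equiv, THF, −78 °C) is hydroxylated with an enantiopure (camphorsulfonyl)oxaziridine, antipode chosen by a test run, and a cold buffered quench comes back to the route at 13.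

**Step 5.** The risks are ionisation or transesterification of the substrate's own allylic acetate under the iridium conditions, redox isomerisation of the allylic alcohol, and only moderate enantioselectivity for an α-branched enal. The fallback replaces the catalytic redox coupling by a stoichiometric reagent-controlled allylation at the aldehyde level. It sets out from 9. MnO2 in CH2Cl2 gives (2E,6E)-3,7-dimethyl-8-oxoocta-2,6-dien-1-yl acetate F4. B-allyldiisopinocampheylborane made from (−)-α-pinene (Et2O, −78 °C; NaBO3·4H2O work-up) adds to the Re face through a Zimmerman–Traxler transition state and comes back to the route at 10.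

**Step 8.** The risk is partial epimerisation of C2 by acid- or fluoride-promoted ring–chain tautomerism during or after desilylation. The fallback unmasks O2 oxidatively at a remote benzylic carbon, without acid, base or fluoride at C2. It sets out from 5. Acetalisation with 4-methoxybenzyl alcohol (pyridinium p-toluenesulfonate, CH2Cl2, 4 Å molecular sieves) gives 2-[(4-methoxyphenyl)methoxy]-4-methyl-1-benzofuran-3(2H)-one F5. Me3SiOSO2CF3/Et3N gives the aromatic 2-[(4-methoxyphenyl)methoxy]-4-methyl-3-(trimethylsilyloxy)-1-benzofuran F6. The same palladium-catalysed dearomative allylation with 11, using the appropriate enantiomer of the ligand, gives (2R)-2-[(2E,6E,8R)-8-hydroxy-3,7,11-trimethyldodeca-2,6,10-trien-1-yl]-2-[(4-methoxyphenyl)methoxy]-4-methyl-1-benzofuran-3(2H)-one F7. DDQ in CH2Cl2/pH 7 buffer at 0 °C then comes back to the route at 13.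

## Further compounds

F1 | step 7 | 2-bromo-1-(2-hydroxy-6-methylphenyl)ethanone | O=C(CBr)c1c(C)cccc1O
F2 | step 7 | 4-methyl-1-benzofuran-3(2H)-one | Cc1cccc2OCC(=O)c12
F3 | step 7 | 2-[(2E,6E,8R)-8-hydroxy-3,7,11-trimethyldodeca-2,6,10-trien-1-yl]-4-methyl-1-benzofuran-3(2H)-one (both C2 epimers) | CC(C)=CC[C@@H](O)/C(C)=C/CC/C(C)=C/CC1Oc2cccc(C)c2C1=O
F4 | step 5 | (2E,6E)-3,7-dimethyl-8-oxoocta-2,6-dien-1-yl acetate | O=C/C(C)=C/CC/C(C)=C/COC(C)=O
F5 | step 8 | 2-[(4-methoxyphenyl)methoxy]-4-methyl-1-benzofuran-3(2H)-one (racemic) | Cc1cccc2OC(OCc3ccc(OC)cc3)C(=O)c12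
F6 | step 8 | 2-[(4-methoxyphenyl)methoxy]-4-methyl-3-(trimethylsilyloxy)-1-benzofuran | Cc1cccc2oc(OCc3ccc(OC)cc3)c(O[Si](C)(C)C)c12
F7 | step 8 | (2R)-2-[(2E,6E,8R)-8-hydroxy-3,7,11-trimethyldodeca-2,6,10-trien-1-yl]-2-[(4-methoxyphenyl)methoxy]-4-methyl-1-benzofuran-3(2H)-one | CC(C)=CC[C@@H](O)/C(C)=C/CC/C(C)=C/C[C@@]1(OCc3ccc(OC)cc3)Oc2cccc(C)c2C1=O
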